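The route rests on cutting the O–C3 bond of the furanone, which turns the oxygen bridge into a free tertiary C10 hydroxyl and leaves a plain C2=C3 enone in a ten-membered carbocycle. The key step exploits the α′-hydroxy enone array O10–C10–C1(=O)–C2=C3: across the ring O10 can reach only C3, so one aerobic palladium-catalysed operation forms O–C3, closes the five-membered furanone ring and regenerates C2=C3 with no stereocentre at stake. Its precursor is the ten-membered E-enone that already carries the free C10 hydroxyl, the cis-fused C6/C7 methylene lactone and the acetonide-protected C8 ester, assembled by Evans aldol, Evans–Tishchenko coupling, carbonylative lactonisation and ring-closing metathesis.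

Key step: step 21

Remark: germacranolide numbering of the target is used throughout (C1 ketone, C2=C3, C4 CHMe, C6 lactone carbinol, C7, C8 acyloxy carbinol, C10 quaternary, C11–C13 methylene lactone); the target SMILES defines a cis-fused lactone (H6 and H7 syn) with C11 and O8 syn along C6–C9, and the route is built for this; compounds 5–9, 15, 16, 23 and 30–32 are carried as mixtures at the C1 carbinol, which step 19 removes; 10 and 24 are taken as purchasable.

Step 1
Reactants: 1 (R)-lactic acid
Product: 2 (2R,5R)-2-tert-butyl-5-methyl-1,3-dioxolan-4-one (cis)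
Conditions: t-BuCHO, TsOH·H2O (cat.), H2SO4 (cat.), pentane, reflux, Dean–Stark trap; crystallisation from pentane at −78 °C
Reagents that add atoms: pivalaldehyde CC(C)(C)C=O
Why: Acid-catalysed acetalisation of the α-hydroxy acid with water removal should favour the cis-2,5-disubstituted dioxolanone, which is brought to one diastereomer by cold crystallisation while the lactate centre is untouched.

Step 2
Reactants: 2 (2R,5R)-2-tert-butyl-5-methyl-1,3-dioxolan-4-one
Product: 4 (2R,5S)-2-tert-butyl-5-methyl-5-(3-methylbut-2-en-1-yl)-1,3-dioxolan-4-one, via lithium enolate 3 (not isolated)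
Conditions: LiN(i-Pr)2, THF, −78 °C; then Me2C=CHCH2Br, −78 → −20 °C
Reagents that add atoms: prenyl bromide CC(C)=CCBr
Why: Enolate alkylation with self-regeneration of the stereocentre: the planar enolate should be attacked anti to the tert-butyl group, so prenyl takes the place of the former hydrogen and fixes C10 in the configuration of the target.

Step 3
Reactants: 4 (2R,5S)-2-tert-butyl-5-methyl-5-(3-methylbut-2-en-1-yl)-1,3-dioxolan-4-one
Product: 6 (4S)-4,7-dimethylocta-1,6-diene-3,4-diol (C3 epimers), via lactol 5 (not isolated)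
Conditions: i-Bu2AlH, CH2Cl2, −78 °C; then CH2=CHMgBr (4 equiv), THF, −78 → 0 °C; aq. potassium sodium tartrate
Reagents that add atoms: vinylmagnesium bromide C=C[Mg]Br
Why: One-pot partial reduction and Grignard addition: the aluminium lactolate formed at −78 °C should open to the α-alkoxy aldehyde when the vinyl Grignard reagent is added and be vinylated at C1, whose configuration is irrelevant because C1 is oxidised in step 19.

Step 4
Reactants: 6 (4S)-4,7-dimethylocta-1,6-diene-3,4-diol
Product: 7 (4S)-4,7-dimethyl-3,4-bis(triethylsilyloxy)octa-1,6-diene (C3 epimers)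
Conditions: Et3SiOTf, 2,6-lutidine, CH2Cl2, −78 → 0 °C
Reagents that add atoms: triethylsilyl trifluoromethanesulfonate CC[Si](CC)(CC)OS(=O)(=O)C(F)(F)F
Why: Silylation with a silyl triflate and a hindered pyridine base should cap both the secondary allylic and the tertiary hydroxyl, masking them against the boron, aluminium and Grignard reagents used later.

Step 5
Reactants: 7 (4S)-4,7-dimethyl-3,4-bis(triethylsilyloxy)octa-1,6-diene
Product: 9 (3S)-3-methyl-3,4-bis(triethylsilyloxy)hex-5-enal (C4 epimers; carries C8–C10 and C1–C2), via secondary ozonide 8 (not isolated)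
Conditions: O3 (1 equiv), CH2Cl2, −78 °C; then PPh3, −78 °C → rt
Reagents that add atoms: ozone [O-][O+]=O
Why: Chemoselective ozonolysis: the electron-rich trisubstituted prenyl alkene should react far faster than the monosubstituted vinyl group deactivated by its allylic silyloxy substituent, and reductive work-up gives the C8 aldehyde.

Step 6
Reactants: 10 3-bromobut-3-enoic acid; 11 (R)-4-benzyloxazolidin-2-one
Product: 13 (R)-4-benzyl-3-(3-bromobut-3-enoyl)oxazolidin-2-one, via mixed pivalic anhydride 12 (not isolated)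
Conditions: t-BuCOCl, Et3N, THF, −20 °C; then 11, LiCl, −20 °C → rt
Reagents that add atoms: none
Why: Mixed-anhydride N-acylation of the oxazolidinone under LiCl/Et3N activation needs no strong base, so the β,γ-unsaturated vinyl bromide should not move into conjugation.

Step 7
Reactants: 13 (R)-4-benzyl-3-(3-bromobut-3-enoyl)oxazolidin-2-one; 9 (3S)-3-methyl-3,4-bis(triethylsilyloxy)hex-5-enal
Product: 15 (R)-4-benzyl-3-[(2R,3S,5S)-2-(1-bromoethenyl)-3-hydroxy-5-methyl-5,6-bis(triethylsilyloxy)oct-7-enoyl]oxazolidin-2-one, via dibutylboron (Z)-enolate 14 (not isolated)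
Conditions: 13, Bu2BOTf, i-Pr2NEt, CH2Cl2, −78 → 0 °C; then 9, −78 → 0 °C; pH 7 buffer, MeOH, H2O2, 0 °C
Reagents that add atoms: none
Why: Evans syn aldol reaction: the (Z)-boron enolate reacts through a Zimmerman–Traxler chair whose face is dictated by the benzyl group of the (R)-auxiliary, which should set C7 and C8 together with C11 and O8 syn along C6–C9 in the absolute sense of the target, the 1-bromovinyl group taking the role of the usual α-methyl.

Step 8
Reactants: 15 (R)-4-benzyl-3-[(2R,3S,5S)-2-(1-bromoethenyl)-3-hydroxy-5-methyl-5,6-bis(triethylsilyloxy)oct-7-enoyl]oxazolidin-2-one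
Product: 16 (2R,3S,5S)-2-(1-bromoethenyl)-3-hydroxy-N-methoxy-N,5-dimethyl-5,6-bis(triethylsilyloxy)oct-7-enamide
Conditions: MeNH(OMe)·HCl, AlMe3, CH2Cl2, −20 → 0 °C; aq. potassium sodium tartrate
Reagents that add atoms: N,O-dimethylhydroxylamine hydrochloride CNOC.Cl
Why: Weinreb transamidation of the imide by the aluminium amide is assisted by the free β-hydroxyl and should release the auxiliary without disturbing C7.

Step 9
Reactants: 17 methyl (S)-3-hydroxy-2-methylpropanoate
Product: 18 methyl (S)-3-(tert-butyldimethylsilyloxy)-2-methylpropanoate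
Conditions: t-BuMe2SiCl, imidazole, CH2Cl2, 0 °C → rt
Reagents that add atoms: tert-butyldimethylsilyl chloride CC(C)(C)[Si](C)(C)Cl
Why: Routine silylation of the primary alcohol protects it through the reduction–olefination that follows.

Step 10
Reactants: 18 methyl (S)-3-(tert-butyldimethylsilyloxy)-2-methylpropanoate
Product: 20 (R)-tert-butyldimethyl[(2-methylbut-3-en-1-yl)oxy]silane, via silyloxy aldehyde 19 (not isolated)
Conditions: i-Bu2AlH, CH2Cl2, −78 °C; then Ph3P=CH2 (from Ph3PCH3Br, KN(SiMe3)2), THF, −78 °C → rt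
Reagents that add atoms: methylenetriphenylphosphorane C=P(c1ccccc1)(c1ccccc1)c1ccccc1
Why: One-pot ester reduction and Wittig methylenation: the aluminium hemiacetal should release the α-chiral aldehyde only in the presence of the non-stabilised ylide, so the former ester carbon becomes the C3 vinyl group without epimerisation of C4.

Step 11
Reactants: 20 (R)-tert-butyldimethyl[(2-methylbut-3-en-1-yl)oxy]silane
Product: 21 (R)-4-bromo-3-methylbut-1-ene
Conditions: Ph3PBr2 (from PPh3, Br2), CH2Cl2, 0 °C → rt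
Reagents that add atoms: dibromotriphenylphosphorane BrP(Br)(c1ccccc1)(c1ccccc1)c1ccccc1
Why: Appel-type direct conversion of a silyl ether into the bromide proceeds by SN2 displacement at the primary carbon of an oxyphosphonium ion and should leave the neighbouring C4 centre untouched.

Step 12
Reactants: 21 (R)-4-bromo-3-methylbut-1-ene; 16 (2R,3S,5S)-2-(1-bromoethenyl)-3-hydroxy-N-methoxy-N,5-dimethyl-5,6-bis(triethylsilyloxy)oct-7-enamide
Product: 23 (3S,6R,7S,9S)-6-(1-bromoethenyl)-7-hydroxy-3,9-dimethyl-9,10-bis(triethylsilyloxy)dodeca-1,11-dien-5-one, via Grignard reagent 22 (not isolated)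
Conditions: 21, Mg, THF, 0 °C → rt, solution decanted from Mg; then 16, THF, −20 → 0 °C; aq. NH4Cl
Reagents that add atoms: none
Why: Weinreb ketone synthesis: the Grignard reagent, used at once at or below 0 °C to avoid homoallyl–cyclopropylcarbinyl scrambling of C4, should first form the C8 magnesium alkoxide (which disfavours deprotonation at C7) and then add once to the chelating N-methoxy amide, the vinyl bromide being inert to Grignard reagents without a catalyst.

Step 13
Reactants: 24 (R)-3-bromo-2-hydroxy-2-methylpropanoic acid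
Product: 26 (S)-2,3-dihydroxy-2-methylpropanoic acid, via sodium glycidate 25 (not isolated)
Conditions: NaOH (3 equiv), H2O, 0 → 60 °C; then aq. HCl to pH 2, continuous extraction (EtOAc)
Reagents that add atoms: sodium hydroxide [Na+].[OH-]
Why: Intramolecular Williamson closure to the glycidate followed by SN2 opening by hydroxide at the unsubstituted CH2 never touches the quaternary centre, so its configuration should be retained (the descriptor changes from R to S only because O replaces Br).

Step 14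
Reactants: 26 (S)-2,3-dihydroxy-2-methylpropanoic acid
Product: 28 methyl (S)-2,2,4-trimethyl-1,3-dioxolane-4-carboxylate, via methyl ester diol 27 (not isolated)
Conditions: Me2C(OMe)2, MeOH, TsOH·H2O (cat.), 50 °C
Reagents that add atoms: 2,2-dimethoxypropane COC(C)(C)OC; methanol CO
Why: Fischer esterification and transacetalisation in one flask, 2,2-dimethoxypropane serving as acetonide source and water scavenger, should give the protected ester.

Step 15
Reactants: 28 methyl (S)-2,2,4-trimethyl-1,3-dioxolane-4-carboxylate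
Product: 29 (S)-2,2,4-trimethyl-1,3-dioxolane-4-carbaldehyde
Conditions: i-Bu2AlH, CH2Cl2, −78 °C; MeOH, aq. potassium sodium tartrate
Reagents that add atoms: none
Why: Partial reduction of an α-alkoxy ester at −78 °C should stop at the aldehyde, which has no α-hydrogen and cannot epimerise.

Step 16
Reactants: 23 (3S,6R,7S,9S)-6-(1-bromoethenyl)-7-hydroxy-3,9-dimethyl-9,10-bis(triethylsilyloxy)dodeca-1,11-dien-5-one; 29 (S)-2,2,4-trimethyl-1,3-dioxolane-4-carbaldehyde
Product: 30 (3S,5S,6S,7S,9S)-6-(1-bromoethenyl)-5-hydroxy-3,9-dimethyl-9,10-bis(triethylsilyloxy)dodeca-1,11-dien-7-yl (S)-2,2,4-trimethyl-1,3-dioxolane-4-carboxylate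
Conditions: 29 (4 equiv), SmI2 (30 mol %), THF, −10 °C
Reagents that add atoms: none
Why: Evans–Tishchenko reaction: the samarium-bound hemiacetal of the C8 hydroxyl and 29 delivers hydride intramolecularly to the C6 ketone through a chair-like transition state, which should give the 1,3-anti C6 carbinol while the aldehyde becomes the C8 ester, so C6 is set and O6 and O8 are told apart in one operation.

Step 17
Reactants: 30 (3S,5S,6S,7S,9S)-6-(1-bromoethenyl)-5-hydroxy-3,9-dimethyl-9,10-bis(triethylsilyloxy)dodeca-1,11-dien-7-yl (S)-2,2,4-trimethyl-1,3-dioxolane-4-carboxylate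
Product: 31 (1S,3S)-3-methyl-1-[(2S,3S)-2-[(2S)-2-methylbut-3-en-1-yl]-4-methylidene-5-oxooxolan-3-yl]-3,4-bis(triethylsilyloxy)hex-5-en-1-yl (S)-2,2,4-trimethyl-1,3-dioxolane-4-carboxylate
Conditions: Pd(PPh3)4 (10 mol %), CO (1 atm), Et3N, MeCN, 65 °C
Reagents that add atoms: carbon monoxide [C-]#[O+]
Why: Palladium-catalysed carbonylative lactonisation of a 3-bromohomoallylic alcohol: oxidative addition of zerovalent palladium to the vinyl bromide, CO insertion and capture of the acylpalladium by the C6 hydroxyl should give the α-methylene-γ-butyrolactone, cis-fused because C6 and C7 are already set.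

Step 18
Reactants: 31 (1S,3S)-3-methyl-1-[(2S,3S)-2-[(2S)-2-methylbut-3-en-1-yl]-4-methylidene-5-oxooxolan-3-yl]-3,4-bis(triethylsilyloxy)hex-5-en-1-yl (S)-2,2,4-trimethyl-1,3-dioxolane-4-carboxylate
Product: 32 (1S,3S)-3,4-dihydroxy-3-methyl-1-[(2S,3S)-2-[(2S)-2-methylbut-3-en-1-yl]-4-methylidene-5-oxooxolan-3-yl]hex-5-en-1-yl (S)-2,2,4-trimethyl-1,3-dioxolane-4-carboxylate
Conditions: HF·pyridine, pyridine, THF, 0 °C → rt
Reagents that add atoms: none
Why: Fluoride-mediated desilylation buffered by pyridine should free the C1 and C10 hydroxyls without touching the acetonide, the ester or the lactone.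

Step 19
Reactants: 32 (1S,3S)-3,4-dihydroxy-3-methyl-1-[(2S,3S)-2-[(2S)-2-methylbut-3-en-1-yl]-4-methylidene-5-oxooxolan-3-yl]hex-5-en-1-yl (S)-2,2,4-trimethyl-1,3-dioxolane-4-carboxylate
Product: 33 (1S,3S)-3-hydroxy-3-methyl-1-[(2S,3S)-2-[(2S)-2-methylbut-3-en-1-yl]-4-methylidene-5-oxooxolan-3-yl]-4-oxohex-5-en-1-yl (S)-2,2,4-trimethyl-1,3-dioxolane-4-carboxylate
Conditions: Dess–Martin periodinane, NaHCO3, CH2Cl2, 0 °C
Reagents that add atoms: none
Why: Dess–Martin oxidation should convert the secondary allylic C1 carbinol into the vinyl ketone, the tertiary C10 hydroxyl being unoxidisable, and thereby merge both C1 epimers.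

Step 20
Reactants: 33 (1S,3S)-3-hydroxy-3-methyl-1-[(2S,3S)-2-[(2S)-2-methylbut-3-en-1-yl]-4-methylidene-5-oxooxolan-3-yl]-4-oxohex-5-en-1-yl (S)-2,2,4-trimethyl-1,3-dioxolane-4-carboxylate
Product: 34 (2E,4S,6S,7S,8S,10S)-10-hydroxy-1-oxo-8-[(S)-2,2,4-trimethyl-1,3-dioxolane-4-carbonyloxy]germacra-2,11(13)-dien-12,6-olide
Conditions: second-generation Hoveyda–Grubbs catalyst RuCl2(H2IMes)(=CH-C6H4-2-O-i-Pr) (15 mol %), toluene (1 mM), 80 °C, argon sparge
Reagents that add atoms: none
Why: Ring-closing metathesis at high dilution should join the C3 vinyl group to the vinyl ketone to give the ten-membered C2=C3 enone, the electron-poor 1,1-disubstituted methylene lactone being a poor metathesis partner; the E isomer is drawn, and a Z isomer would serve equally because step 21 erases the alkene geometry.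

Step 21
Reactants: 34 (2E,4S,6S,7S,8S,10S)-10-hydroxy-1-oxo-8-[(S)-2,2,4-trimethyl-1,3-dioxolane-4-carbonyloxy]germacra-2,11(13)-dien-12,6-olide
Product: 35 (4S,6S,7S,8S,10S)-3,10-epoxy-1-oxo-8-[(S)-2,2,4-trimethyl-1,3-dioxolane-4-carbonyloxy]germacra-2,11(13)-dien-12,6-olide (acetonide of the target)
Conditions: Pd(O2CCF3)2 (20 mol %), DMSO (40 mol %), Na2HPO4, 4 Å molecular sieves, O2 (1 atm), toluene, 60 °C
Reagents that add atoms: none
Why: Divalent palladium coordinates C2=C3 and the C10 hydroxyl adds to C3 (oxypalladation, equivalent to a transannular oxa-Michael addition followed by palladation at C2), giving a C2-bound palladium enolate of the bridged tetrahydrofuranone; β-hydride elimination of H3 then restores C2=C3 and the zerovalent palladium released is reoxidised by O2. The closest known reaction type is the aerobic Wacker-type oxidative cyclisation of acyclic α′-hydroxy enones to 3(2H)-furanones under divalent palladium catalysis. The one ring formed, the five-membered furanone O–C10–C1–C2–C3, closes in a 5-endo-trig mode across the ten-membered ring. No stereocentre is created, because the transient C3 centre returns to sp2, which is also why E and Z enones should converge. The step needs regio- and chemoselectivity: only attack of O10 on C3 gives a five-membered ring, the tertiary alcohol cannot be oxidised to a carbonyl, and the methylene lactone, esters and acetonide should be inert under these neutral oxidative conditions.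

Step 22
Reactants: 35 (4S,6S,7S,8S,10S)-3,10-epoxy-1-oxo-8-[(S)-2,2,4-trimethyl-1,3-dioxolane-4-carbonyloxy]germacra-2,11(13)-dien-12,6-olide
Product: 36 (4S,6S,7S,8S,10S)-8-[(S)-2,3-dihydroxy-2-methylpropanoyloxy]-3,10-epoxy-1-oxogermacra-2,11(13)-dien-12,6-olide (CNP0263764.3)
Conditions: AcOH/H2O/THF (3:1:1), 45 °C
Reagents that add atoms: none
Why: Acid-catalysed acetal hydrolysis should remove the isopropylidene group under conditions that the furanone (a vinylogous ester), the methylene lactone and the C8 ester tolerate.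

Compound list
1 | (R)-lactic acid | C[C@@H](O)C(=O)O | starting material
2 | (2R,5R)-2-tert-butyl-5-methyl-1,3-dioxolan-4-one | C[C@H]1O[C@@H](C(C)(C)C)OC1=O | intermediate
3 | lithium enolate of 2 (not isolated) | CC1=C([O-])O[C@H](C(C)(C)C)O1.[Li+] | intermediate
4 | (2R,5S)-2-tert-butyl-5-methyl-5-(3-methylbut-2-en-1-yl)-1,3-dioxolan-4-one | C[C@@]1(CC=C(C)C)O[C@@H](C(C)(C)C)OC1=O | intermediate
5 | lactol of 4, 2-tert-butyl-5-methyl-5-prenyl-1,3-dioxolan-4-ol, present as its aluminium alkoxide (not isolated) | C[C@@]1(CC=C(C)C)O[C@@H](C(C)(C)C)OC1O | intermediate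
6 | (4S)-4,7-dimethylocta-1,6-diene-3,4-diol | C=CC(O)[C@@](C)(O)CC=C(C)C | intermediate
7 | (4S)-4,7-dimethyl-3,4-bis(triethylsilyloxy)octa-1,6-diene | C=CC(O[Si](CC)(CC)CC)[C@@](C)(O[Si](CC)(CC)CC)CC=C(C)C | intermediate
8 | secondary ozonide (1,2,4-trioxolane) of the prenyl alkene of 7 (not isolated) | CC1(C)OOC(C[C@](C)(O[Si](CC)(CC)CC)C(O[Si](CC)(CC)CC)C=C)O1 | intermediate
9 | (3S)-3-methyl-3,4-bis(triethylsilyloxy)hex-5-enal | O=CC[C@](C)(O[Si](CC)(CC)CC)C(O[Si](CC)(CC)CC)C=C | intermediate
10 | 3-bromobut-3-enoic acid | C=C(Br)CC(=O)O | starting material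
11 | (R)-4-benzyloxazolidin-2-one | O=C1N[C@H](Cc2ccccc2)CO1 | starting material
12 | 3-bromobut-3-enoic pivalic anhydride (not isolated) | C=C(Br)CC(=O)OC(=O)C(C)(C)C | intermediate
13 | (R)-4-benzyl-3-(3-bromobut-3-enoyl)oxazolidin-2-one | C=C(Br)CC(=O)N1[C@H](Cc2ccccc2)COC1=O | intermediate
14 | dibutylboron (Z)-enolate of 13 (not isolated) | C=C(Br)/C=C(\OB(CCCC)CCCC)N1[C@H](Cc2ccccc2)COC1=O | intermediate
15 | (R)-4-benzyl-3-[(2R,3S,5S)-2-(1-bromoethenyl)-3-hydroxy-5-methyl-5,6-bis(triethylsilyloxy)oct-7-enoyl]oxazolidin-2-one | C=C(Br)[C@H]([C@@H](O)C[C@](C)(O[Si](CC)(CC)CC)C(O[Si](CC)(CC)CC)C=C)C(=O)N1[C@H](Cc2ccccc2)COC1=O | intermediate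
16 | (2R,3S,5S)-2-(1-bromoethenyl)-3-hydroxy-N-methoxy-N,5-dimethyl-5,6-bis(triethylsilyloxy)oct-7-enamide | CON(C)C(=O)[C@H](C(Br)=C)[C@@H](O)C[C@](C)(O[Si](CC)(CC)CC)C(O[Si](CC)(CC)CC)C=C | intermediate
17 | methyl (S)-3-hydroxy-2-methylpropanoate | COC(=O)[C@@H](C)CO | starting material
18 | methyl (S)-3-(tert-butyldimethylsilyloxy)-2-methylpropanoate | COC(=O)[C@@H](C)CO[Si](C)(C)C(C)(C)C | intermediate
19 | (S)-3-(tert-butyldimethylsilyloxy)-2-methylpropanal (not isolated) | O=C[C@@H](C)CO[Si](C)(C)C(C)(C)C | intermediate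
20 | (R)-tert-butyldimethyl[(2-methylbut-3-en-1-yl)oxy]silane | C=C[C@@H](C)CO[Si](C)(C)C(C)(C)C | intermediate
21 | (R)-4-bromo-3-methylbut-1-ene | C=C[C@@H](C)CBr | intermediate
22 | [(R)-2-methylbut-3-en-1-yl]magnesium bromide (not isolated) | C=C[C@@H](C)C[Mg]Br | intermediate
23 | (3S,6R,7S,9S)-6-(1-bromoethenyl)-7-hydroxy-3,9-dimethyl-9,10-bis(triethylsilyloxy)dodeca-1,11-dien-5-one | C=C[C@@H](C)CC(=O)[C@H](C(Br)=C)[C@@H](O)C[C@](C)(O[Si](CC)(CC)CC)C(O[Si](CC)(CC)CC)C=C | intermediate
24 | (R)-3-bromo-2-hydroxy-2-methylpropanoic acid | C[C@](O)(CBr)C(=O)O | starting material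
25 | sodium (S)-2-methyloxirane-2-carboxylate (not isolated) | C[C@]1(CO1)C(=O)[O-].[Na+] | intermediate
26 | (S)-2,3-dihydroxy-2-methylpropanoic acid | C[C@](O)(CO)C(=O)O | intermediate
27 | methyl (S)-2,3-dihydroxy-2-methylpropanoate (not isolated) | COC(=O)[C@@](C)(O)CO | intermediate
28 | methyl (S)-2,2,4-trimethyl-1,3-dioxolane-4-carboxylate | COC(=O)[C@@]1(C)OC(C)(C)OC1 | intermediate
29 | (S)-2,2,4-trimethyl-1,3-dioxolane-4-carbaldehyde | O=C[C@@]1(C)OC(C)(C)OC1 | intermediate
30 | (3S,5S,6S,7S,9S)-6-(1-bromoethenyl)-5-hydroxy-3,9-dimethyl-9,10-bis(triethylsilyloxy)dodeca-1,11-dien-7-yl (S)-2,2,4-trimethyl-1,3-dioxolane-4-carboxylate | C=C[C@@H](C)C[C@H](O)[C@H](C(Br)=C)[C@@H](OC(=O)[C@@]1(C)OC(C)(C)OC1)C[C@](C)(O[Si](CC)(CC)CC)C(O[Si](CC)(CC)CC)C=C | intermediate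
31 | (1S,3S)-3-methyl-1-[(2S,3S)-2-[(2S)-2-methylbut-3-en-1-yl]-4-methylidene-5-oxooxolan-3-yl]-3,4-bis(triethylsilyloxy)hex-5-en-1-yl (S)-2,2,4-trimethyl-1,3-dioxolane-4-carboxylate | C=C1C(=O)O[C@@H](C[C@H](C)C=C)[C@H]1[C@@H](OC(=O)[C@@]2(C)OC(C)(C)OC2)C[C@](C)(O[Si](CC)(CC)CC)C(O[Si](CC)(CC)CC)C=C | intermediate
32 | (1S,3S)-3,4-dihydroxy-3-methyl-1-[(2S,3S)-2-[(2S)-2-methylbut-3-en-1-yl]-4-methylidene-5-oxooxolan-3-yl]hex-5-en-1-yl (S)-2,2,4-trimethyl-1,3-dioxolane-4-carboxylate | C=C1C(=O)O[C@@H](C[C@H](C)C=C)[C@H]1[C@@H](OC(=O)[C@@]2(C)OC(C)(C)OC2)C[C@](C)(O)C(O)C=C | intermediate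
33 | (1S,3S)-3-hydroxy-3-methyl-1-[(2S,3S)-2-[(2S)-2-methylbut-3-en-1-yl]-4-methylidene-5-oxooxolan-3-yl]-4-oxohex-5-en-1-yl (S)-2,2,4-trimethyl-1,3-dioxolane-4-carboxylate | C=C1C(=O)O[C@@H](C[C@H](C)C=C)[C@H]1[C@@H](OC(=O)[C@@]2(C)OC(C)(C)OC2)C[C@](C)(O)C(=O)C=C | intermediate
34 | (2E,4S,6S,7S,8S,10S)-10-hydroxy-1-oxo-8-[(S)-2,2,4-trimethyl-1,3-dioxolane-4-carbonyloxy]germacra-2,11(13)-dien-12,6-olide (precursor of the key step) | C=C1C(=O)O[C@H]2C[C@H](C)/C=C/C(=O)[C@](C)(C[C@H](OC(=O)[C@@]3(C)OC(C)(C)OC3)[C@@H]12)O | intermediate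
35 | (4S,6S,7S,8S,10S)-3,10-epoxy-1-oxo-8-[(S)-2,2,4-trimethyl-1,3-dioxolane-4-carbonyloxy]germacra-2,11(13)-dien-12,6-olide (acetonide of the target) | C=C1C(=O)O[C@H]2C[C@H](C)C3=CC(=O)[C@](C)(C[C@H](OC(=O)[C@@]4(C)OC(C)(C)OC4)[C@@H]12)O3 | intermediate
36 | (4S,6S,7S,8S,10S)-8-[(S)-2,3-dihydroxy-2-methylpropanoyloxy]-3,10-epoxy-1-oxogermacra-2,11(13)-dien-12,6-olide (CNP0263764.3) | C=C1C(=O)O[C@H]2C[C@H](C)C3=CC(=O)[C@](C)(C[C@H](OC(=O)[C@@](C)(O)CO)[C@@H]12)O3 | target

Total step count: 22. Longest linear sequence: 15 steps (steps 1–5, 7, 8, 12, 16–22).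

Steps most likely to fail

Step 21. The transannular oxypalladation may be slow across the ring, and a palladium hydride formed in the cycle may shift the exocyclic C11=C13 alkene into the lactone ring. The fallback sets out from 34: camphorsulfonic acid in CH2Cl2 should bring about the transannular oxa-Michael addition of the C10 hydroxyl to C3 and give the saturated bridged tetrahydrofuran-3-one F1. Me3SiOTf and Et3N convert it into the C1–C2 trimethylsilyl enol ether F2, PhSeCl gives the C2 phenylselenide F3, and H2O2 with pyridine oxidises selenium, after which syn-elimination toward the only available hydrogen (H3) delivers 35, where the route is rejoined.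

Step 20. Closure of the ten-membered ring may lose to oligomerisation, or stall because the vinyl ketone is an electron-poor partner that chelates ruthenium. The fallback sets out from 32: ring-closing metathesis of the diol itself, with the free allylic alcohol as the second partner and the same ruthenium catalyst at high dilution, should give the ten-membered allylic alcohol F4 as C1 epimers. Oxidation of the allylic carbinol with MnO2 then returns to 34.

Step 16. Hemiacetal formation with the hindered α-quaternary aldehyde 29 may be too slow, leaving time for retro-aldol cleavage or C7 epimerisation of 23. The fallback sets out from 23: Evans–Tishchenko reduction with unhindered methoxyacetaldehyde and catalytic SmI2 should give the C8 methoxyacetate F5 with the same anti C6 carbinol. Carbonylative lactonisation as in step 17 gives lactone F6, and Yb(OTf)3-catalysed methanolysis removes the methoxyacetate to give the C8 alcohol F7. Yamaguchi esterification (2,4,6-trichlorobenzoyl chloride, Et3N, DMAP) with (S)-2,2,4-trimethyl-1,3-dioxolane-4-carboxylic acid F8, made from 28 with LiOH, returns to 31.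

Further compounds
F1 | step 21 | (4S,6S,7S,8S,10S)-3,10-epoxy-1-oxo-8-[(S)-2,2,4-trimethyl-1,3-dioxolane-4-carbonyloxy]germacr-11(13)-en-12,6-olide (C3 epimers) | C=C1C(=O)O[C@H]2C[C@H](C)C3CC(=O)[C@](C)(C[C@H](OC(=O)[C@@]4(C)OC(C)(C)OC4)[C@@H]12)O3
F2 | step 21 | C1–C2 trimethylsilyl enol ether of F1 | C=C1C(=O)O[C@H]2C[C@H](C)C3C=C(O[Si](C)(C)C)[C@](C)(C[C@H](OC(=O)[C@@]4(C)OC(C)(C)OC4)[C@@H]12)O3
F3 | step 21 | 2-phenylselanyl derivative of F1 | C=C1C(=O)O[C@H]2C[C@H](C)C3C([Se]c5ccccc5)C(=O)[C@](C)(C[C@H](OC(=O)[C@@]4(C)OC(C)(C)OC4)[C@@H]12)O3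
F4 | step 20 | (2E,4S,6S,7S,8S,10S)-1,10-dihydroxy-8-[(S)-2,2,4-trimethyl-1,3-dioxolane-4-carbonyloxy]germacra-2,11(13)-dien-12,6-olide (C1 epimers) | C=C1C(=O)O[C@H]2C[C@H](C)/C=C/C(O)[C@](C)(C[C@H](OC(=O)[C@@]3(C)OC(C)(C)OC3)[C@@H]12)O
F5 | step 16 | (3S,5S,6S,7S,9S)-6-(1-bromoethenyl)-5-hydroxy-3,9-dimethyl-9,10-bis(triethylsilyloxy)dodeca-1,11-dien-7-yl methoxyacetate | C=C[C@@H](C)C[C@H](O)[C@H](C(Br)=C)[C@@H](OC(=O)COC)C[C@](C)(O[Si](CC)(CC)CC)C(O[Si](CC)(CC)CC)C=C
F6 | step 16 | methoxyacetate analogue of 31 | C=C1C(=O)O[C@@H](C[C@H](C)C=C)[C@H]1[C@@H](OC(=O)COC)C[C@](C)(O[Si](CC)(CC)CC)C(O[Si](CC)(CC)CC)C=C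
F7 | step 16 | C8 alcohol corresponding to 31 | C=C1C(=O)O[C@@H](C[C@H](C)C=C)[C@H]1[C@@H](O)C[C@](C)(O[Si](CC)(CC)CC)C(O[Si](CC)(CC)CC)C=C
F8 | step 16 | (S)-2,2,4-trimethyl-1,3-dioxolane-4-carboxylic acid | OC(=O)[C@@]1(C)OC(C)(C)OC1
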